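**Strategy.** The 1,2-dioxolane (O1–O2–C3–C4–C5) is taken apart into a ketone-level peroxycarbenium ion at C3 and a 2-methyl-1-alkene that supplies C4 and C5. One SnCl4-mediated [3+2] annulation forges the C3–C4 bond and the O1–C5 bond, closing the ring and creating both quaternary centres. It exploits the unsubstituted C4 methylene flanked by two fully substituted peroxy carbons: C5 is the Markovnikov terminus of a 1,1-disubstituted alkene. The precursor pair is a triethylsilylperoxy methyl ketal, whose acetic acid arm is masked as an (S)-configured bis-silylated diol stub (later destroyed by glycol cleavage), and an alkene carrying an (E)-vinyl iodide for a final Suzuki triene assembly.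

Key step: step 7

Remark: C3 carries the acetic acid arm and C5 the chain; the C3 descriptor is S in 13 and 14 and R in 15, 16 and 19 only because oxidation of the stub changes CIP priorities, no bond at C3 being touched. The annulation is not expected to be fully selective at either new centre, so isolation of the single isomer relies on the stub making all products diastereomers; if the facial bias at C3 runs the other way, (S)-glycidol is used in the same sequence.

**Step 1**
Reactants: 1 undec-10-ynoic acid
Product: 2 dodec-11-yn-2-one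
Conditions: MeLi (3.2 equiv), THF, 0 °C to rt; aq. HCl quench
Reagents that add atoms: methyllithium, [Li]C
Why: Ketone synthesis from a lithium carboxylate: MeLi adds to give a stable gem-dialkoxide that releases the methyl ketone only on hydrolysis, and the acetylide formed alongside is reprotonated on work-up.

**Step 2**
Reactants: 2 dodec-11-yn-2-one
Product: 3 2-methyldodec-1-en-11-yne
Conditions: Ph3PCH3Br, KOtBu, THF, 0 °C to rt
Reagents that add atoms: methyltriphenylphosphonium bromide, C[P+](c1ccccc1)(c1ccccc1)c1ccccc1.[Br-]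
Why: Wittig methylenation of the methyl ketone gives the 1,1-disubstituted alkene; the ylide is too weak a base to consume the terminal alkyne.

**Step 3**
Reactants: 3 2-methyldodec-1-en-11-yne
Product: 5 (1E)-1-iodo-11-methyldodeca-1,11-diene, via alkenylzirconocene chloride 4 (not isolated)
Conditions: Cp2Zr(H)Cl (1.1 equiv), THF, rt; then I2, 0 °C
Reagents that add atoms: iodine, I-I; zirconocene chloride hydride, [H][Zr](Cl)(C1C=CC=C1)C1C=CC=C1 (its zirconium stays only in 4)
Why: Schwartz hydrozirconation adds Zr–H syn and anti-Markovnikov to the terminal alkyne much faster than to the 1,1-disubstituted alkene, and iodinolysis with retention gives the E-vinyl iodide.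

**Step 4**
Reactants: 6 (R)-glycidol
Product: 7 (S)-4-methylpent-4-ene-1,2-diol
Conditions: CH2=C(CH3)MgBr (2.5 equiv), CuI (10 mol %), THF, −30 to 0 °C; aq. NH4Cl
Reagents that add atoms: isopropenylmagnesium bromide, CC(=C)[Mg]Br
Why: Copper-catalysed Grignard opening of the epoxide at its unsubstituted carbon (SN2) leaves the stereocentre untouched, so (R)-glycidol gives the (S)-diol (descriptor change by priority only).

**Step 5**
Reactants: 7 (S)-4-methylpent-4-ene-1,2-diol
Product: 8 (S)-4-methyl-1,2-bis(triisopropylsilyloxy)pent-4-ene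
Conditions: iPr3SiOTf (2.3 equiv), 2,6-lutidine, CH2Cl2, 0 °C to rt
Reagents that add atoms: triisopropylsilyl triflate, CC(C)[Si](OS(=O)(=O)C(F)(F)F)(C(C)C)C(C)C
Why: Silylation with the triflate caps both hydroxyls as hindered TIPS ethers that tolerate Lewis acid and do not participate at a neighbouring cation.

**Step 6**
Reactants: 8 (S)-4-methyl-1,2-bis(triisopropylsilyloxy)pent-4-ene
Product: 10 triethyl{[(4S)-2-methoxy-4,5-bis(triisopropylsilyloxy)pentan-2-yl]peroxy}silane, via hydroperoxy ketal 9 (not isolated)
Conditions: O3, CH2Cl2/MeOH (4:1), NaHCO3, −78 °C; concentrate cold; Et3SiCl, imidazole, DMF, 0 °C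
Reagents that add atoms: ozone, [O-][O+]=O; methanol, CO; chlorotriethylsilane, CC[Si](Cl)(CC)CC
Why: Criegee ozonolysis: the primary ozonide splits into formaldehyde and the more substituted carbonyl oxide, methanol traps the latter as the hydroperoxy ketal, and O-silylation caps it; the ketal carbon forms as an epimer mixture of no consequence because it becomes planar in step 7.

**Step 7**
Reactants: 10 triethylsilylperoxy ketal; 5 (1E)-1-iodo-11-methyldodeca-1,11-diene
Product: 13 (3S,5S)-3-[(2S)-2,3-bis(triisopropylsilyloxy)propyl]-5-[(9E)-10-iododec-9-en-1-yl]-3,5-dimethyl-1,2-dioxolane, via peroxycarbenium ion 11 (not isolated), via tertiary carbenium ion 12 (not isolated)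
Conditions: SnCl4 (1.1 equiv), 5 (1.5 equiv), CH2Cl2, −78 °C; aq. NaHCO3; chromatography
Reagents that add atoms: none
Why: SnCl4 abstracts methoxide from 10 to give peroxycarbenium ion 11; the CH2 terminus of the 1,1-disubstituted alkene of 5 attacks C3 (new C3–C4 bond, Markovnikov) to give tertiary carbenium ion 12, and the silylperoxy oxygen then captures C5 with transfer of Et3Si to methoxide. The closest known reaction type is the Lewis acid-mediated [3+2] annulation of triethylsilylperoxy ketals (peroxycarbenium ions) with alkenes, which is established for 1,1-disubstituted alkenes and gives 3,3,5,5-tetrasubstituted 1,2-dioxolanes. The five-membered ring is closed in a stepwise cationic [3+2] mode: intermolecular C3–C4 bond formation, then O1–C5 collapse of the peroxy oxygen onto the carbenium centre (formally 5-endo with respect to the former C4=C5 bond, a cation capture and so not stereoelectronically restricted). C3 is set in the C–C bond-forming event, where the β-silyloxy stereocentre of the stub differentiates the faces of 11 (polar 1,3-anti model: the new C3–O bond ends anti to the Cβ–O bond, the required sense for the (S)-stub); C5 is set in the ring closure, where the bulky stub on C3 and the long chain on C5 should prefer opposite faces of the envelope, again the required relationship. Neither bias is expected to be complete, so the step relies on the stub making all four possible isomers diastereomers, and the (3S,5S) isomer 13 is isolated by chromatography (if necessary at the stage of diol 14). Chemoselectivity for the 1,1-disubstituted alkene over the vinyl iodide is needed and is secured by the low nucleophilicity of the iodoalkene and by the tertiary cation available only from the former, while the hindered TIPS ethers neither ionise nor capture the cations at −78 °C.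

**Step 8**
Reactants: 13 annulation product
Product: 14 (2S)-3-[(3S,5S)-5-[(9E)-10-iododec-9-en-1-yl]-3,5-dimethyl-1,2-dioxolan-3-yl]propane-1,2-diol
Conditions: Bu4NF (3 equiv), THF, 0 °C to rt
Reagents that add atoms: none
Why: Fluoride-mediated desilylation removes both TIPS groups; the fully substituted peroxide has no hydrogen on its carbons and so cannot undergo base-induced Kornblum–DeLaMare cleavage, and the vinyl iodide is inert.

**Step 9**
Reactants: 14 dioxolanyl diol
Product: 16 2-[(3R,5S)-5-[(9E)-10-iododec-9-en-1-yl]-3,5-dimethyl-1,2-dioxolan-3-yl]acetic acid, via dioxolanylacetaldehyde 15 (not isolated)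
Conditions: NaIO4, THF/pH 7 buffer, 0 °C; then NaClO2, NaH2PO4, 2-methyl-2-butene, t-BuOH/H2O, 0 °C
Reagents that add atoms: sodium chlorite, [Na+].[O-]Cl=O
Why: Malaprade glycol cleavage destroys the stub stereocentre and gives the β-peroxy aldehyde, which is oxidised at once under buffered Pinnick conditions so that no base is present to trigger retro-oxa-Michael opening at C3.

**Step 10**
Reactants: 17 (E)-pent-2-enal
Product: 18 2-[(1E,3E)-hexa-1,3-dien-1-yl]-4,4,5,5-tetramethyl-1,3,2-dioxaborolane
Conditions: CH2(Bpin)2, LiTMP, THF, 0 °C; then 17, −78 °C to rt; aq. NH4Cl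
Reagents that add atoms: bis(pinacolboryl)methane, CC1(C)OB(CB2OC(C)(C)C(C)(C)O2)OC1(C)C
Why: Boron-Wittig olefination: the α-boryl carbanion adds 1,2 to the enal and syn B–O elimination gives the E-alkenyl boronate, the existing E-alkene being untouched.

**Step 11**
Reactants: 16 iodoalkenyl dioxolane acid; 18 dienyl boronate
Product: 19 2-[(3R,5S)-5-[(9E,11E,13E)-hexadeca-9,11,13-trien-1-yl]-3,5-dimethyl-1,2-dioxolan-3-yl]acetic acid
Conditions: Pd(PPh3)4 (5 mol %), aq. K3PO4 (3 equiv), 18 (1.3 equiv), THF, 40 °C, degassed, dark; acidify to pH 4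
Reagents that add atoms: none
Why: Suzuki–Miyaura coupling: oxidative addition of zerovalent palladium to the C–I bond, transmetalation and reductive elimination proceed with retention at both alkenes to give the E,E,E-triene, while the carboxylate and the peroxide are spectators.

**Compound list**

1 | undec-10-ynoic acid | C#CCCCCCCCCC(=O)O | starting material
2 | dodec-11-yn-2-one | CC(=O)CCCCCCCCC#C | intermediate
3 | 2-methyldodec-1-en-11-yne | C=C(C)CCCCCCCCC#C | intermediate
4 | chlorobis(cyclopentadienyl)[(1E)-11-methyldodeca-1,11-dien-1-yl]zirconium | C=C(C)CCCCCCCC/C=C/[Zr](Cl)(C1C=CC=C1)C1C=CC=C1 | intermediate (not isolated)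
5 | (1E)-1-iodo-11-methyldodeca-1,11-diene | C=C(C)CCCCCCCC/C=C/I | intermediate
6 | (R)-glycidol | OC[C@@H]1CO1 | starting material
7 | (S)-4-methylpent-4-ene-1,2-diol | C=C(C)C[C@H](O)CO | intermediate
8 | (S)-4-methyl-1,2-bis(triisopropylsilyloxy)pent-4-ene | C=C(C)C[C@H](O[Si](C(C)C)(C(C)C)C(C)C)CO[Si](C(C)C)(C(C)C)C(C)C | intermediate
9 | (4S)-2-hydroperoxy-2-methoxy-4,5-bis(triisopropylsilyloxy)pentane (both C2 epimers) | COC(C)(OO)C[C@H](O[Si](C(C)C)(C(C)C)C(C)C)CO[Si](C(C)C)(C(C)C)C(C)C | intermediate (not isolated)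
10 | triethyl{[(4S)-2-methoxy-4,5-bis(triisopropylsilyloxy)pentan-2-yl]peroxy}silane (both C2 epimers) | COC(C)(OO[Si](CC)(CC)CC)C[C@H](O[Si](C(C)C)(C(C)C)C(C)C)CO[Si](C(C)C)(C(C)C)C(C)C | intermediate
11 | peroxycarbenium ion, the O-(triethylsilyloxy)oxocarbenium ion of (4S)-4,5-bis(triisopropylsilyloxy)pentan-2-one | CC(=[O+]O[Si](CC)(CC)CC)C[C@H](O[Si](C(C)C)(C(C)C)C(C)C)CO[Si](C(C)C)(C(C)C)C(C)C | intermediate (not isolated)
12 | tertiary carbenium ion at C5 after C3–C4 bond formation, open-chain triethylsilyl peroxide | I/C=C/CCCCCCCC[C+](C)C[C@](C)(C[C@H](O[Si](C(C)C)(C(C)C)C(C)C)CO[Si](C(C)C)(C(C)C)C(C)C)OO[Si](CC)(CC)CC | intermediate (not isolated)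
13 | (3S,5S)-3-[(2S)-2,3-bis(triisopropylsilyloxy)propyl]-5-[(9E)-10-iododec-9-en-1-yl]-3,5-dimethyl-1,2-dioxolane | I/C=C/CCCCCCCC[C@@]1(C)C[C@](C)(C[C@H](O[Si](C(C)C)(C(C)C)C(C)C)CO[Si](C(C)C)(C(C)C)C(C)C)OO1 | intermediate
14 | (2S)-3-[(3S,5S)-5-[(9E)-10-iododec-9-en-1-yl]-3,5-dimethyl-1,2-dioxolan-3-yl]propane-1,2-diol | I/C=C/CCCCCCCC[C@@]1(C)C[C@](C)(C[C@H](O)CO)OO1 | intermediate
15 | 2-[(3R,5S)-5-[(9E)-10-iododec-9-en-1-yl]-3,5-dimethyl-1,2-dioxolan-3-yl]acetaldehyde | I/C=C/CCCCCCCC[C@@]1(C)C[C@](C)(CC=O)OO1 | intermediate (not isolated)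
16 | 2-[(3R,5S)-5-[(9E)-10-iododec-9-en-1-yl]-3,5-dimethyl-1,2-dioxolan-3-yl]acetic acid | I/C=C/CCCCCCCC[C@@]1(C)C[C@](C)(CC(=O)O)OO1 | intermediate
17 | (E)-pent-2-enal | CC/C=C/C=O | starting material
18 | 2-[(1E,3E)-hexa-1,3-dien-1-yl]-4,4,5,5-tetramethyl-1,3,2-dioxaborolane | CC/C=C/C=C/B1OC(C)(C)C(C)(C)O1 | intermediate
19 | 2-[(3R,5S)-5-[(9E,11E,13E)-hexadeca-9,11,13-trien-1-yl]-3,5-dimethyl-1,2-dioxolan-3-yl]acetic acid | CC/C=C/C=C/C=C/CCCCCCCC[C@@]1(C)C[C@](C)(CC(=O)O)OO1 | target

**Step count.** Total: 11 steps. Longest linear sequence: 7 steps (1, 2, 3, 7, 8, 9, 11 or 4, 5, 6, 7, 8, 9, 11).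

**Steps most likely to fail**

Step 7. The tertiary carbenium ion 12 may be diverted by proton loss or chloride capture before the hindered silylperoxy oxygen closes the ring, and facial discrimination at C3 and C5 may be too weak for a practical isolation. The fallback separates C–C bond formation from ring closure (Hosomi–Sakurai allylation, then cycloperoxymercuration and demercuration); it sets out from ketone 2 and peroxyketal 10 and comes back at 13. Ketone 2 is converted with LDA (2.1 equiv) and PhNTf2 into dodec-1-en-11-yn-2-yl triflate F1. Kumada coupling of F1 with Me3SiCH2MgCl under Pd(PPh3)4 catalysis gives trimethyl(2-methylidenedodec-11-yn-1-yl)silane F2. Hydrozirconation of F2 as in step 3 gives the alkenylzirconocene chloride F3, and iodinolysis gives [(11E)-12-iodo-2-methylidenedodec-11-en-1-yl]trimethylsilane F4. This allylsilane is far more nucleophilic than 5 and intercepts ion 11 (SnCl4, CH2Cl2, −78 °C); the β-silyl cation collapses by loss of Me3Si to (2S,4R,15E)-16-iodo-4-methyl-6-methylidene-1,2-bis(triisopropylsilyloxy)hexadec-15-en-4-yl triethylsilyl peroxide F5. K2CO3 in MeOH frees the corresponding hydroperoxide F6. Hg(OAc)2 with catalytic HClO4 in CH2Cl2 then closes the ring in the Markovnikov sense to the 5-(acetoxymercuriomethyl) dioxolane F7. NaBH4 in aq. NaOH replaces mercury by hydrogen, which turns the CH2Hg group into the C5 methyl group of 13. Diastereomers are separated as in the main route.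

Step 11. The O–O bond may be reduced by zerovalent palladium or triphenylphosphine, and the triene may lose geometric purity under warm basic aqueous conditions. The fallback is a palladium-, phosphine- and base-free copper-mediated Stille-type coupling; it sets out from 17 and 16 and comes back at 19. Hodgson olefination of 17 (Bu3SnCHBr2, CrCl2, LiI, THF/DMF) gives tributyl[(1E,3E)-hexa-1,3-dien-1-yl]stannane F8. F8 is coupled with 16 by Cu(O2CC4H3S) (copper thiophene-2-carboxylate, monovalent copper, 1.5 equiv) in NMP at 0 °C to give 19.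

Step 6. The primary ozonide may fragment in the wrong direction (formaldehyde O-oxide), or the hydroperoxy ketal 9 may be lost by reversion to ketone or Hock/Criegee-type rearrangement during concentration and silylation. The fallback makes the peroxycarbenium precursor by radical silylperoxidation of an enol ether; it sets out from 8 and comes back at 13. Ozonolysis of 8 with reductive work-up (O3, CH2Cl2, −78 °C; Me2S) gives (4S)-4,5-bis(triisopropylsilyloxy)pentan-2-one F9. LDA and then tBuMe2SiCl give tert-butyldimethyl{[(4S)-4,5-bis(triisopropylsilyloxy)pent-1-en-2-yl]oxy}silane F10. Isayama–Mukaiyama-type peroxidation (Co(acac)2 catalyst, O2, Et3SiH) puts hydrogen on the CH2 carbon and the silylperoxy group on the oxygenated carbon, giving the silyl monoperoxyketal F11. F11 replaces 10 in step 7, where SnCl4 removes the silyloxy group to generate the same ion 11 and, with 5, gives 13.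

**Further compounds**

F1 | step 7 | dodec-1-en-11-yn-2-yl trifluoromethanesulfonate | C=C(OS(=O)(=O)C(F)(F)F)CCCCCCCCC#C
F2 | step 7 | trimethyl(2-methylidenedodec-11-yn-1-yl)silane | C=C(C[Si](C)(C)C)CCCCCCCCC#C
F3 | step 7 | chlorobis(cyclopentadienyl)[(1E)-11-(trimethylsilylmethyl)dodeca-1,11-dien-1-yl]zirconium | C=C(C[Si](C)(C)C)CCCCCCCC/C=C/[Zr](Cl)(C1C=CC=C1)C1C=CC=C1
F4 | step 7 | [(11E)-12-iodo-2-methylidenedodec-11-en-1-yl]trimethylsilane | C=C(C[Si](C)(C)C)CCCCCCCC/C=C/I
F5 | step 7 | (2S,4R,15E)-16-iodo-4-methyl-6-methylidene-1,2-bis(triisopropylsilyloxy)hexadec-15-en-4-yl triethylsilyl peroxide | I/C=C/CCCCCCCCC(=C)C[C@](C)(C[C@H](O[Si](C(C)C)(C(C)C)C(C)C)CO[Si](C(C)C)(C(C)C)C(C)C)OO[Si](CC)(CC)CC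
F6 | step 7 | (2S,4R,15E)-16-iodo-4-methyl-6-methylidene-1,2-bis(triisopropylsilyloxy)hexadec-15-en-4-yl hydroperoxide | I/C=C/CCCCCCCCC(=C)C[C@](C)(C[C@H](O[Si](C(C)C)(C(C)C)C(C)C)CO[Si](C(C)C)(C(C)C)C(C)C)OO
F7 | step 7 | {(3S,5S)-5-[(2S)-2,3-bis(triisopropylsilyloxy)propyl]-3-[(9E)-10-iododec-9-en-1-yl]-5-methyl-1,2-dioxolan-3-yl}methylmercury acetate | I/C=C/CCCCCCCC[C@@]1(C[Hg]OC(C)=O)C[C@](C)(C[C@H](O[Si](C(C)C)(C(C)C)C(C)C)CO[Si](C(C)C)(C(C)C)C(C)C)OO1
F8 | step 11 | tributyl[(1E,3E)-hexa-1,3-dien-1-yl]stannane | CC/C=C/C=C/[Sn](CCCC)(CCCC)CCCC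
F9 | step 6 | (4S)-4,5-bis(triisopropylsilyloxy)pentan-2-one | CC(=O)C[C@H](O[Si](C(C)C)(C(C)C)C(C)C)CO[Si](C(C)C)(C(C)C)C(C)C
F10 | step 6 | tert-butyldimethyl{[(4S)-4,5-bis(triisopropylsilyloxy)pent-1-en-2-yl]oxy}silane | C=C(O[Si](C)(C)C(C)(C)C)C[C@H](O[Si](C(C)C)(C(C)C)C(C)C)CO[Si](C(C)C)(C(C)C)C(C)C
F11 | step 6 | tert-butyldimethyl{[(4S)-2-(triethylsilylperoxy)-4,5-bis(triisopropylsilyloxy)pentan-2-yl]oxy}silane (both C2 epimers) | CC(O[Si](C)(C)C(C)(C)C)(OO[Si](CC)(CC)CC)C[C@H](O[Si](C(C)C)(C(C)C)C(C)C)CO[Si](C(C)C)(C(C)C)C(C)C
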